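**Retrosynthetic overview**
1. The route rests on one feature of ring A (C1–C5, C10): the C3–O bond, the C1=C2 double bond and the sp2 carbon C10 stand in a 1,4-relationship, which is what O2 added across C3/C10 of a cyclohexa-1,3-diene leaves after O–O cleavage.
2. Last disconnections: the C3 dienoate (Yamaguchi esterification; acid from (R)-2-methylbutanoic acid), the C13 acetate, and the C7 carbinol by addition of a 2-metallated allyl silyl ether to a C7 ketone from the face opposite the C5 methyl. A ring B 7,8-dione would sit as its C6=C7 enol and take the organometal at C8, so C8 is carried as a silyl-protected carbinol through this addition and re-oxidised afterwards.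
3. Ring B: aldol condensation C9→C10 of the 1,5-diketone gives the C8(=O)–C9=C10–C1=C2 dienone; the C10 carbonyl comes from the endoperoxide via the cis-diol, C3 silylation and C10 oxidation.
4. Ring A: enantioselective Diels–Alder of butadiene with tiglic aldehyde sets C4/C5; Wittig olefination and conjugate reduction build C6–C9; bromination and double dehydrobromination give the diene.
5. Order of ring formation: ring A (step 1), the temporary 1,2-dioxane bridge (step 6, opened in step 7), ring B (step 10).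

Key step: step 6

Convention: eremophilane numbering (ring A = C1–C5 and C10, ring B = C5–C10, C11–C13 on C7, methyls on C4 and C5); β is the face carrying both methyl groups, α the opposite face.
Remark (assumption): the facial sense of step 1 is taken from the accepted transition-state model for 2-substituted enals on this (S)-catalyst (formyl C–H···O contact, diene on the Cα Re face); the (R)-catalyst is equally accessible should the adduct prove antipodal.

**Route**

Step 1
Reactants: 1 buta-1,3-diene; 2 tiglic aldehyde [(E)-2-methylbut-2-enal]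
Product: 3 (1R,6R)-1,6-dimethylcyclohex-3-ene-1-carbaldehyde
Conditions: (S)-3,3-diphenyl-1-(2-methylphenyl)tetrahydro-1H,3H-pyrrolo[1,2-c][1,3,2]oxazaborole (C24H24BNO, 20 mol%), (CF3SO2)2NH (17 mol%), CH2Cl2, −78 to −20 °C
Reagents that add atoms: none
Why: Oxazaborolidinium-catalysed enantioselective Diels–Alder reaction in which the catalyst-bound s-trans enal is attacked on its Cα Re face to set C5, while suprafacial addition to the E-enal places the C4 methyl cis to the C5 methyl.

Step 2
Reactants: 3 (1R,6R)-1,6-dimethylcyclohex-3-ene-1-carbaldehyde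
Product: 4 (E)-4-[(1R,6R)-1,6-dimethylcyclohex-3-en-1-yl]but-3-en-2-one
Conditions: Ph3P=CHC(O)CH3, toluene, 110 °C
Reagents that add atoms: 1-(triphenylphosphoranylidene)propan-2-one, CC(=O)C=P(c1ccccc1)(c1ccccc1)c1ccccc1
Why: Wittig olefination with a stabilised keto ylide, for which the non-enolisable neopentyl aldehyde has no competing pathway and the E-enone is expected; no stereocentre is touched.

Step 3
Reactants: 4 (E)-4-[(1R,6R)-1,6-dimethylcyclohex-3-en-1-yl]but-3-en-2-one
Product: 5 4-[(1R,6R)-1,6-dimethylcyclohex-3-en-1-yl]butan-2-one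
Conditions: Cu(OAc)2·H2O (3 mol%), 1,2-bis(diphenylphosphino)benzene (3 mol%), (EtO)2MeSiH, t-BuOH, toluene, rt
Reagents that add atoms: none
Why: Copper hydride conjugate reduction, which reduces only the electron-poor C6=C7 bond (t-BuOH protonates the copper enolate) and leaves the isolated ring alkene alone.

Step 4
Reactants: 5 4-[(1R,6R)-1,6-dimethylcyclohex-3-en-1-yl]butan-2-one
Product: 6 4-[(1R,2R,4R,5R)-4,5-dibromo-1,2-dimethylcyclohexyl]butan-2-one
Conditions: Br2 (1.0 equiv), CH2Cl2, −78 °C
Reagents that add atoms: bromine, BrBr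
Why: Electrophilic anti addition of bromine to the ring alkene, much faster at −78 °C than α-bromination of the ketone; trans-diaxial opening of the bromonium ion should favour the isomer drawn, and the configuration of the two C–Br centres is of no consequence because both are removed in step 5.

Step 5
Reactants: 6 4-[(1R,2R,4R,5R)-4,5-dibromo-1,2-dimethylcyclohexyl]butan-2-one
Product: 7 4-[(1R,6R)-1,6-dimethylcyclohexa-2,4-dien-1-yl]butan-2-one
Conditions: DBU (4 equiv), toluene, 100 °C
Reagents that add atoms: none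
Why: Twofold E2 dehydrobromination (the vicinal dibromide, then the allylic bromide), where quaternary C5 leaves anti β-hydrogens only at C10 and C3, so the C10=C1–C2=C3 diene forms without touching C4.

Step 6
Reactants: 7 4-[(1R,6R)-1,6-dimethylcyclohexa-2,4-dien-1-yl]butan-2-one
Product: 8 4-[(1S,4R,5S,6S)-5,6-dimethyl-2,3-dioxabicyclo[2.2.2]oct-7-en-5-yl]butan-2-one (O–O bridge across C3 and C10 on the α face)
Conditions: O2, 5,10,15,20-tetraphenylporphyrin (1 mol%), visible light, CH2Cl2, −78 °C
Reagents that add atoms: dioxygen, O=O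
Why: Energy transfer from the porphyrin triplet gives singlet oxygen, which adds in a concerted suprafacial [4+2] cycloaddition across the termini C3 and C10 of the s-cis-locked ring A diene, something ground-state oxygen cannot do. The closest known reaction type is the photooxygenation of cyclohexa-1,3-dienes to 2,3-dioxabicyclo[2.2.2]oct-5-enes, as in the conversion of α-terpinene into ascaridole. The only ring closed is the temporary 1,2-dioxane, formed in the cycloaddition mode as a two-atom O–O bridge over C3/C10 with both C–O bonds made on one face and C1=C2 left behind. The two new stereocentres C3 and C10 are set together by the face of approach: the β face carries both cis methyls, one of them necessarily pseudoaxial, while the α face offers only C4–H and the methylene of the C5 chain, so the bridge should form α and C3–O end trans to the C4 methyl. The selectivities needed are this π-facial preference, expected to be moderate, and [4+2] over the ene pathway, for which only C4–H is available. The low temperature keeps the endoperoxide from rearranging and the chain ketone is inert to singlet oxygen.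

Step 7
Reactants: 8 4-[(1S,4R,5S,6S)-5,6-dimethyl-2,3-dioxabicyclo[2.2.2]oct-7-en-5-yl]butan-2-one
Product: 9 4-[(1S,2R,5S,6S)-2,5-dihydroxy-1,6-dimethylcyclohex-3-en-1-yl]butan-2-one
Conditions: thiourea, MeOH, 0 °C to rt
Reagents that add atoms: none
Why: Thiourea reduction of the peroxide O–O bond, which should give the cis-1,4-diol with C3 and C10 unchanged and leaves the alkene and ketone alone.

Step 8
Reactants: 9 4-[(1S,2R,5S,6S)-2,5-dihydroxy-1,6-dimethylcyclohex-3-en-1-yl]butan-2-one
Product: 10 4-[(1S,2R,5S,6S)-5-{[tert-butyl(diphenyl)silyl]oxy}-2-hydroxy-1,6-dimethylcyclohex-3-en-1-yl]butan-2-one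
Conditions: t-BuPh2SiCl, imidazole, DMF, 0 °C
Reagents that add atoms: tert-butyl(chloro)diphenylsilane, CC(C)(C)[Si](Cl)(c1ccccc1)c1ccccc1
Why: Regioselective silylation, in which the bulky chloride should take the C3 hydroxyl because the C10 hydroxyl is neopentyl (next to quaternary C5) and can be tied up as a hemiketal with the C8 ketone.

Step 9
Reactants: 10 4-[(1S,2R,5S,6S)-5-{[tert-butyl(diphenyl)silyl]oxy}-2-hydroxy-1,6-dimethylcyclohex-3-en-1-yl]butan-2-one
Product: 11 4-[(1S,5S,6S)-5-{[tert-butyl(diphenyl)silyl]oxy}-1,6-dimethyl-2-oxocyclohex-3-en-1-yl]butan-2-one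
Conditions: nPr4N[RuO4] (5 mol%), N-methylmorpholine N-oxide, 4 Å molecular sieves, CH2Cl2, rt
Reagents that add atoms: none
Why: Ley–Griffith oxidation of the allylic C10 alcohol to the enone under neutral conditions; the only adjacent sp3 centre, C5, is quaternary.

Step 10
Reactants: 11 4-[(1S,5S,6S)-5-{[tert-butyl(diphenyl)silyl]oxy}-1,6-dimethyl-2-oxocyclohex-3-en-1-yl]butan-2-one
Product: 13 3α-[tert-butyl(diphenyl)silyloxy]-11,12,13-trinoreremophila-1,9-dien-8-one, via cis-ketol 12 (not isolated)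
Conditions: NaOMe, MeOH, 0 °C to rt
Reagents that add atoms: none
Why: Intramolecular aldol condensation (the ring-closing half of a Robinson annulation), in which only the C9 methyl enolate reaches C10 through a six-membered transition state and E1cB loss of water gives the conjugated dienone, so C10 becomes sp2 and no new stereocentre remains.

Step 11
Reactants: 13 3α-[tert-butyl(diphenyl)silyloxy]-11,12,13-trinoreremophila-1,9-dien-8-one
Product: 14 7α-acetoxy-3α-[tert-butyl(diphenyl)silyloxy]-11,12,13-trinoreremophila-1,9-dien-8-one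
Conditions: Mn(OAc)3·2H2O, benzene, reflux (water separator)
Reagents that add atoms: manganese triacetate dihydrate, CC(=O)[O-].CC(=O)[O-].CC(=O)[O-].[Mn+3].O.O
Why: Mn(OAc)3 α′-acetoxylation of an enone through the manganese enolate, which functionalises C7 as the only sp3 α-position; the equatorial 7α-acetate is expected, and the C7 configuration is of no consequence because C7 is oxidised in step 15.

Step 12
Reactants: 14 7α-acetoxy-3α-[tert-butyl(diphenyl)silyloxy]-11,12,13-trinoreremophila-1,9-dien-8-one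
Product: 15 7α-acetoxy-3α-[tert-butyl(diphenyl)silyloxy]-11,12,13-trinoreremophila-1,9-dien-8β-ol
Conditions: NaBH4, CeCl3·7H2O, MeOH, −78 °C; quench cold
Reagents that add atoms: none
Why: Luche 1,2-reduction, where axial hydride delivery anti to the angular C5 methyl should give the pseudoequatorial 8β-alcohol (a centre removed again in step 20) and the cold quench prevents acetyl migration.

Step 13
Reactants: 15 7α-acetoxy-3α-[tert-butyl(diphenyl)silyloxy]-11,12,13-trinoreremophila-1,9-dien-8β-ol
Product: 16 7α-acetoxy-3α-[tert-butyl(diphenyl)silyloxy]-8β-(triethylsilyloxy)-11,12,13-trinoreremophila-1,9-diene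
Conditions: Et3SiOTf, 2,6-lutidine, CH2Cl2, −78 °C
Reagents that add atoms: triethylsilyl trifluoromethanesulfonate, CC[Si](CC)(CC)OS(=O)(=O)C(F)(F)F
Why: Silylation of a hindered secondary alcohol with a silyl triflate and a hindered base, conditions that do not move the neighbouring acetate.

Step 14
Reactants: 16 7α-acetoxy-3α-[tert-butyl(diphenyl)silyloxy]-8β-(triethylsilyloxy)-11,12,13-trinoreremophila-1,9-diene
Product: 17 3α-[tert-butyl(diphenyl)silyloxy]-8β-(triethylsilyloxy)-11,12,13-trinoreremophila-1,9-dien-7α-ol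
Conditions: iBu2AlH, CH2Cl2, −78 °C; aq. Rochelle salt
Reagents that add atoms: none
Why: Reductive cleavage of the acetate at −78 °C, chosen over alkoxide methanolysis so that the C8 silyl group does not migrate to O7.

Step 15
Reactants: 17 3α-[tert-butyl(diphenyl)silyloxy]-8β-(triethylsilyloxy)-11,12,13-trinoreremophila-1,9-dien-7α-ol
Product: 18 3α-[tert-butyl(diphenyl)silyloxy]-8β-(triethylsilyloxy)-11,12,13-trinoreremophila-1,9-dien-7-one
Conditions: nPr4N[RuO4] (5 mol%), N-methylmorpholine N-oxide, 4 Å molecular sieves, CH2Cl2, rt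
Reagents that add atoms: none
Why: Ley–Griffith oxidation under neutral conditions to the C7 ketone, whose C8 neighbour is a protected carbinol so that, unlike a 7,8-dione, it stays in the keto form.

Step 16
Reactants: 19 2-bromoprop-2-en-1-ol
Product: 20 (2-bromoprop-2-en-1-yloxy)(tert-butyl)dimethylsilane
Conditions: t-BuMe2SiCl, imidazole, CH2Cl2, 0 °C to rt
Reagents that add atoms: tert-butyl(chloro)dimethylsilane, CC(C)(C)[Si](C)(C)Cl
Why: Standard silylation of a primary allylic alcohol.

Step 17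
Reactants: 18 3α-[tert-butyl(diphenyl)silyloxy]-8β-(triethylsilyloxy)-11,12,13-trinoreremophila-1,9-dien-7-one; 20 (2-bromoprop-2-en-1-yloxy)(tert-butyl)dimethylsilane
Product: 23 13-[tert-butyl(dimethyl)silyloxy]-3α-[tert-butyl(diphenyl)silyloxy]-8β-(triethylsilyloxy)eremophila-1,9,11(12)-trien-7β-ol, via vinyllithium 21 (not isolated), via vinylcerium dichloride 22 (not isolated)
Conditions: 20, t-BuLi (2.0 equiv), Et2O, −78 °C; then anhydrous CeCl3, THF, −78 °C; then 18, −78 °C; aq. NH4Cl
Reagents that add atoms: none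
Why: Bromine–lithium exchange, transmetalation to cerium and 1,2-addition of the weakly basic organocerium reagent, which should outrun enolisation at the acidic allylic C8–H; attack from the α face, anti to the pseudoaxial C5 methyl and past the pseudoequatorial C8 silyl ether, sets C7 with the hydroxyl β and the propenyl unit α.

Step 18
Reactants: 23 13-[tert-butyl(dimethyl)silyloxy]-3α-[tert-butyl(diphenyl)silyloxy]-8β-(triethylsilyloxy)eremophila-1,9,11(12)-trien-7β-ol
Product: 24 3α-[tert-butyl(diphenyl)silyloxy]eremophila-1,9,11(12)-triene-7β,8β,13-triol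
Conditions: HF·pyridine, pyridine, THF, 0 °C
Reagents that add atoms: none
Why: Fluoride desilylation graded by silyl group, cleaving the triethylsilyl ether and the primary tert-butyldimethylsilyl ether while the secondary tert-butyldiphenylsilyl ether stays.

Step 19
Reactants: 24 3α-[tert-butyl(diphenyl)silyloxy]eremophila-1,9,11(12)-triene-7β,8β,13-triol
Product: 25 13-acetoxy-3α-[tert-butyl(diphenyl)silyloxy]eremophila-1,9,11(12)-triene-7β,8β-diol
Conditions: Ac2O (1.1 equiv), pyridine, CH2Cl2, −20 °C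
Reagents that add atoms: acetic anhydride, CC(=O)OC(C)=O
Why: Selective acetylation of the primary allylic hydroxyl, the C8 hydroxyl being secondary and flanked by quaternary C7 and the C7 hydroxyl tertiary.

Step 20
Reactants: 25 13-acetoxy-3α-[tert-butyl(diphenyl)silyloxy]eremophila-1,9,11(12)-triene-7β,8β-diol
Product: 26 13-acetoxy-3α-[tert-butyl(diphenyl)silyloxy]-7β-hydroxyeremophila-1,9,11(12)-trien-8-one
Conditions: IBX, DMSO, rt
Reagents that add atoms: none
Why: IBX oxidation of the secondary dienylic C8 alcohol to the dienone; this reagent takes 1,2-diols to α-ketols without C–C cleavage, and the tertiary C7 hydroxyl cannot be oxidised.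

Step 21
Reactants: 26 13-acetoxy-3α-[tert-butyl(diphenyl)silyloxy]-7β-hydroxyeremophila-1,9,11(12)-trien-8-one
Product: 27 13-acetoxy-3α,7β-dihydroxyeremophila-1,9,11(12)-trien-8-one
Conditions: Bu4NF, AcOH, THF, rt
Reagents that add atoms: none
Why: Fluoride cleavage of the silyl ether, buffered with acetic acid to spare the acetate and the tertiary α-ketol.

Step 22
Reactants: 28 (R)-2-methylbutanoic acid
Product: 29 (R)-2-methylbutan-1-ol
Conditions: LiAlH4, Et2O, 0 °C to rt
Reagents that add atoms: none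
Why: Hydride reduction of the carboxylic acid, which does not touch the α-stereocentre.

Step 23
Reactants: 29 (R)-2-methylbutan-1-ol
Product: 31 (2E,4R)-2,4-dimethylhex-2-enal, via (R)-2-methylbutanal 30 (not isolated)
Conditions: TEMPO (10 mol%), PhI(OAc)2, CH2Cl2, rt; then Ph3P=C(CH3)CHO, toluene, 80 °C
Reagents that add atoms: 2-(triphenylphosphoranylidene)propanal, CC(C=O)=P(c1ccccc1)(c1ccccc1)c1ccccc1
Why: Nitroxyl-catalysed oxidation followed in the same pot by Wittig olefination with a stabilised formyl ylide, E-selective for the trisubstituted alkene; the epimerisable aldehyde is never isolated, which protects the stereocentre.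

Step 24
Reactants: 31 (2E,4R)-2,4-dimethylhex-2-enal
Product: 32 ethyl (2E,4E,6R)-4,6-dimethylocta-2,4-dienoate
Conditions: (EtO)2P(O)CH2CO2Et, NaH, THF, 0 °C to rt
Reagents that add atoms: triethyl phosphonoacetate, CCOC(=O)CP(=O)(OCC)OCC
Why: Horner–Wadsworth–Emmons olefination, which should give the 2E double bond.

Step 25
Reactants: 32 ethyl (2E,4E,6R)-4,6-dimethylocta-2,4-dienoate
Product: 33 (2E,4E,6R)-4,6-dimethylocta-2,4-dienoic acid
Conditions: LiOH, THF/MeOH/H2O, rt; then aq. HCl
Reagents that add atoms: lithium hydroxide, [Li+].[OH-]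
Why: Saponification of the ethyl ester; the remote stereocentre and the diene geometry are not affected.

Step 26
Reactants: 27 13-acetoxy-3α,7β-dihydroxyeremophila-1,9,11(12)-trien-8-one; 33 (2E,4E,6R)-4,6-dimethylocta-2,4-dienoic acid
Product: 35 (1S,2S,7S,8aS)-7-[3-(acetyloxy)prop-1-en-2-yl]-7-hydroxy-1,8a-dimethyl-6-oxo-1,2,6,7,8,8a-hexahydronaphthalen-2-yl (2E,4E,6R)-4,6-dimethylocta-2,4-dienoate, via mixed anhydride 34 (not isolated)
Conditions: 33, 2,4,6-Cl3C6H2COCl, Et3N, toluene, rt; then 27, DMAP, toluene, rt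
Reagents that add atoms: none
Why: Yamaguchi esterification, which acylates the secondary C3 hydroxyl with retention (the C3–O bond is not broken) while the tertiary C7 hydroxyl stays free.

**Compound list**
1 | buta-1,3-diene | C=CC=C | starting material
2 | tiglic aldehyde, (E)-2-methylbut-2-enal | C/C=C(\C)C=O | starting material
3 | (1R,6R)-1,6-dimethylcyclohex-3-ene-1-carbaldehyde | O=C[C@]1(C)CC=CC[C@H]1C | intermediate
4 | (E)-4-[(1R,6R)-1,6-dimethylcyclohex-3-en-1-yl]but-3-en-2-one | CC(=O)/C=C/[C@]1(C)CC=CC[C@H]1C | intermediate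
5 | 4-[(1R,6R)-1,6-dimethylcyclohex-3-en-1-yl]butan-2-one | CC(=O)CC[C@]1(C)CC=CC[C@H]1C | intermediate
6 | 4-[(1R,2R,4R,5R)-4,5-dibromo-1,2-dimethylcyclohexyl]butan-2-one | CC(=O)CC[C@]1(C)C[C@@H](Br)[C@H](Br)C[C@H]1C | intermediate
7 | 4-[(1R,6R)-1,6-dimethylcyclohexa-2,4-dien-1-yl]butan-2-one | CC(=O)CC[C@]1(C)C=CC=C[C@H]1C | intermediate
8 | 4-[(1S,4R,5S,6S)-5,6-dimethyl-2,3-dioxabicyclo[2.2.2]oct-7-en-5-yl]butan-2-one | CC(=O)CC[C@]1(C)[C@H]2C=C[C@H](OO2)[C@H]1C | intermediate
9 | 4-[(1S,2R,5S,6S)-2,5-dihydroxy-1,6-dimethylcyclohex-3-en-1-yl]butan-2-one | CC(=O)CC[C@]1(C)[C@H](O)C=C[C@H](O)[C@H]1C | intermediate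
10 | 4-[(1S,2R,5S,6S)-5-{[tert-butyl(diphenyl)silyl]oxy}-2-hydroxy-1,6-dimethylcyclohex-3-en-1-yl]butan-2-one | CC(=O)CC[C@]1(C)[C@H](O)C=C[C@H](O[Si](c2ccccc2)(c2ccccc2)C(C)(C)C)[C@H]1C | intermediate
11 | 4-[(1S,5S,6S)-5-{[tert-butyl(diphenyl)silyl]oxy}-1,6-dimethyl-2-oxocyclohex-3-en-1-yl]butan-2-one | CC(=O)CC[C@]1(C)C(=O)C=C[C@H](O[Si](c2ccccc2)(c2ccccc2)C(C)(C)C)[C@H]1C | intermediate
12 | 10β-hydroxy-3α-[tert-butyl(diphenyl)silyloxy]-11,12,13-trinoreremophil-1-en-8-one (cis-fused ketol) | C[C@@H]1[C@@H](O[Si](c3ccccc3)(c3ccccc3)C(C)(C)C)C=C[C@@]2(O)CC(=O)CC[C@@]12C | intermediate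
13 | 3α-[tert-butyl(diphenyl)silyloxy]-11,12,13-trinoreremophila-1,9-dien-8-one | C[C@@H]1[C@@H](O[Si](c3ccccc3)(c3ccccc3)C(C)(C)C)C=CC2=CC(=O)CC[C@@]12C | intermediate
14 | 7α-acetoxy-3α-[tert-butyl(diphenyl)silyloxy]-11,12,13-trinoreremophila-1,9-dien-8-one | C[C@@H]1[C@@H](O[Si](c3ccccc3)(c3ccccc3)C(C)(C)C)C=CC2=CC(=O)[C@@H](OC(C)=O)C[C@@]12C | intermediate
15 | 7α-acetoxy-3α-[tert-butyl(diphenyl)silyloxy]-11,12,13-trinoreremophila-1,9-dien-8β-ol | C[C@@H]1[C@@H](O[Si](c3ccccc3)(c3ccccc3)C(C)(C)C)C=CC2=C[C@H](O)[C@@H](OC(C)=O)C[C@@]12C | intermediate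
16 | 7α-acetoxy-3α-[tert-butyl(diphenyl)silyloxy]-8β-(triethylsilyloxy)-11,12,13-trinoreremophila-1,9-diene | C[C@@H]1[C@@H](O[Si](c3ccccc3)(c3ccccc3)C(C)(C)C)C=CC2=C[C@H](O[Si](CC)(CC)CC)[C@@H](OC(C)=O)C[C@@]12C | intermediate
17 | 3α-[tert-butyl(diphenyl)silyloxy]-8β-(triethylsilyloxy)-11,12,13-trinoreremophila-1,9-dien-7α-ol | C[C@@H]1[C@@H](O[Si](c3ccccc3)(c3ccccc3)C(C)(C)C)C=CC2=C[C@H](O[Si](CC)(CC)CC)[C@@H](O)C[C@@]12C | intermediate
18 | 3α-[tert-butyl(diphenyl)silyloxy]-8β-(triethylsilyloxy)-11,12,13-trinoreremophila-1,9-dien-7-one | C[C@@H]1[C@@H](O[Si](c3ccccc3)(c3ccccc3)C(C)(C)C)C=CC2=C[C@H](O[Si](CC)(CC)CC)C(=O)C[C@@]12C | intermediate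
19 | 2-bromoprop-2-en-1-ol | C=C(Br)CO | starting material
20 | (2-bromoprop-2-en-1-yloxy)(tert-butyl)dimethylsilane | C=C(Br)CO[Si](C)(C)C(C)(C)C | intermediate
21 | [3-(tert-butyldimethylsilyloxy)prop-1-en-2-yl]lithium | [Li]C(=C)CO[Si](C)(C)C(C)(C)C | intermediate
22 | dichloro[3-(tert-butyldimethylsilyloxy)prop-1-en-2-yl]cerium | Cl[Ce](Cl)C(=C)CO[Si](C)(C)C(C)(C)C | intermediate
23 | 13-[tert-butyl(dimethyl)silyloxy]-3α-[tert-butyl(diphenyl)silyloxy]-8β-(triethylsilyloxy)eremophila-1,9,11(12)-trien-7β-ol | C[C@@H]1[C@@H](O[Si](c3ccccc3)(c3ccccc3)C(C)(C)C)C=CC2=C[C@H](O[Si](CC)(CC)CC)[C@@](O)(C(=C)CO[Si](C)(C)C(C)(C)C)C[C@@]12C | intermediate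
24 | 3α-[tert-butyl(diphenyl)silyloxy]eremophila-1,9,11(12)-triene-7β,8β,13-triol | C[C@@H]1[C@@H](O[Si](c3ccccc3)(c3ccccc3)C(C)(C)C)C=CC2=C[C@H](O)[C@@](O)(C(=C)CO)C[C@@]12C | intermediate
25 | 13-acetoxy-3α-[tert-butyl(diphenyl)silyloxy]eremophila-1,9,11(12)-triene-7β,8β-diol | C[C@@H]1[C@@H](O[Si](c3ccccc3)(c3ccccc3)C(C)(C)C)C=CC2=C[C@H](O)[C@@](O)(C(=C)COC(C)=O)C[C@@]12C | intermediate
26 | 13-acetoxy-3α-[tert-butyl(diphenyl)silyloxy]-7β-hydroxyeremophila-1,9,11(12)-trien-8-one | C[C@@H]1[C@@H](O[Si](c3ccccc3)(c3ccccc3)C(C)(C)C)C=CC2=CC(=O)[C@@](O)(C(=C)COC(C)=O)C[C@@]12C | intermediate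
27 | 13-acetoxy-3α,7β-dihydroxyeremophila-1,9,11(12)-trien-8-one | C[C@@H]1[C@@H](O)C=CC2=CC(=O)[C@@](O)(C(=C)COC(C)=O)C[C@@]12C | intermediate
28 | (R)-2-methylbutanoic acid | CC[C@@H](C)C(=O)O | starting material
29 | (R)-2-methylbutan-1-ol | CC[C@@H](C)CO | intermediate
30 | (R)-2-methylbutanal | CC[C@@H](C)C=O | intermediate
31 | (2E,4R)-2,4-dimethylhex-2-enal | CC[C@@H](C)/C=C(\C)C=O | intermediate
32 | ethyl (2E,4E,6R)-4,6-dimethylocta-2,4-dienoate | CCOC(=O)/C=C/C(C)=C/[C@H](C)CC | intermediate
33 | (2E,4E,6R)-4,6-dimethylocta-2,4-dienoic acid | OC(=O)/C=C/C(C)=C/[C@H](C)CC | intermediate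
34 | (2E,4E,6R)-4,6-dimethylocta-2,4-dienoic 2,4,6-trichlorobenzoic anhydride | O=C(OC(=O)c1c(Cl)cc(Cl)cc1Cl)/C=C/C(C)=C/[C@H](C)CC | intermediate
35 | (1S,2S,7S,8aS)-7-[3-(acetyloxy)prop-1-en-2-yl]-7-hydroxy-1,8a-dimethyl-6-oxo-1,2,6,7,8,8a-hexahydronaphthalen-2-yl (2E,4E,6R)-4,6-dimethylocta-2,4-dienoate | C=C(COC(C)=O)[C@@]1(O)C[C@]2(C)C(=CC1=O)C=C[C@H](OC(=O)/C=C/C(C)=C/[C@H](C)CC)[C@H]2C | target

**Step count**
Total: 26 steps. Longest linear sequence: 21 steps (steps 1–15, 17–21 and 26).

**Steps most likely to fail**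

Step 6. Insufficient π-facial discrimination in the cycloaddition, with singlet oxygen also adding to the methyl-bearing β face, or diversion into the ene pathway at C4–H, would cut the supply of 8. The fallback sets out from 7 and corrects C3 by inversion instead of relying on facial control. The β-face endoperoxide F1 is reduced with thiourea to the 3β,10β-diol F2. A Mitsunobu reaction (4-nitrobenzoic acid, PPh3, diisopropyl azodicarboxylate) inverts the unhindered C3 carbinol, the neopentyl C10 hydroxyl staying out, and gives the 3α-(4-nitrobenzoate) F3. Methanolysis (K2CO3, MeOH) frees the 3α,10β-diol F4, and silylation as in step 8 gives the 3α-silyl ether F5. Oxidation as in step 9 removes the C10 stereocentre and rejoins the route at 11.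

Step 17. Deprotonation of the ketone at the doubly activated C8–H by the organometal, instead of addition to the hindered C7 carbonyl, would return starting ketone or its isomers. The fallback sets out from 18 and builds the propenyl unit from a non-basic two-carbon nucleophile. Reformatsky addition (BrCH2CO2Et, zinc dust, THF) gives the β-hydroxy ester F6. α-Methylenation of its dianion (LiN(iPr)2, then CH2=NMe2+ I−, then MeI and DBU) gives the α-methylene ester F7. Reduction with iBu2AlH gives the allylic diol F8, and HF·pyridine as in step 18 removes the triethylsilyl group to rejoin the route at 24.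

Step 1. Slow turnover of this unreactive enal/diene pair on the catalyst, or incomplete enantiofacial control, would give too little or enantiomerically impure 3. The fallback sets out from 1 and 2 and uses classical resolution. Cycloaddition promoted by EtAlCl2 in CH2Cl2 gives the racemic aldehyde F9, and Pinnick oxidation (NaClO2, NaH2PO4, 2-methylbut-2-ene) gives the racemic acid F10. Crystallisation of its salt with one enantiomer of 1-phenylethylamine, whichever gives the less soluble salt of the wanted acid, and acidification give the (1R,6R)-acid F11. Reduction with LiAlH4 gives the alcohol F12, and Ley–Griffith oxidation returns to the route at 3.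

**Further compounds**
F1 | step 6 | 4-[(1R,4S,5S,6S)-5,6-dimethyl-2,3-dioxabicyclo[2.2.2]oct-7-en-5-yl]butan-2-one (β-face endoperoxide) | CC(=O)CC[C@]1(C)[C@@H]2C=C[C@@H](OO2)[C@H]1C
F2 | step 6 | 3β,10β-diol (C3,C10-bis-epimer of 9) | CC(=O)CC[C@]1(C)[C@@H](O)C=C[C@@H](O)[C@H]1C
F3 | step 6 | 3α-(4-nitrobenzoyloxy)-10β-hydroxy compound | CC(=O)CC[C@]1(C)[C@@H](O)C=C[C@H](OC(=O)c2ccc(cc2)[N+](=O)[O-])[C@H]1C
F4 | step 6 | 3α,10β-diol (C10 epimer of 9) | CC(=O)CC[C@]1(C)[C@@H](O)C=C[C@H](O)[C@H]1C
F5 | step 6 | 3α-[tert-butyl(diphenyl)silyloxy]-10β-hydroxy compound (C10 epimer of 10) | CC(=O)CC[C@]1(C)[C@@H](O)C=C[C@H](O[Si](c2ccccc2)(c2ccccc2)C(C)(C)C)[C@H]1C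
F6 | step 17 | ethyl 2-{7β-hydroxy-3α-[tert-butyl(diphenyl)silyloxy]-8β-(triethylsilyloxy)-11,12,13-trinoreremophila-1,9-dien-7α-yl}acetate | C[C@@H]1[C@@H](O[Si](c3ccccc3)(c3ccccc3)C(C)(C)C)C=CC2=C[C@H](O[Si](CC)(CC)CC)[C@@](O)(CC(=O)OCC)C[C@@]12C
F7 | step 17 | ethyl 2-{7β-hydroxy-3α-[tert-butyl(diphenyl)silyloxy]-8β-(triethylsilyloxy)-11,12,13-trinoreremophila-1,9-dien-7α-yl}prop-2-enoate | C[C@@H]1[C@@H](O[Si](c3ccccc3)(c3ccccc3)C(C)(C)C)C=CC2=C[C@H](O[Si](CC)(CC)CC)[C@@](O)(C(=C)C(=O)OCC)C[C@@]12C
F8 | step 17 | 3α-[tert-butyl(diphenyl)silyloxy]-8β-(triethylsilyloxy)eremophila-1,9,11(12)-triene-7β,13-diol | C[C@@H]1[C@@H](O[Si](c3ccccc3)(c3ccccc3)C(C)(C)C)C=CC2=C[C@H](O[Si](CC)(CC)CC)[C@@](O)(C(=C)CO)C[C@@]12C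
F9 | step 1 | rac-(1R*,6R*)-1,6-dimethylcyclohex-3-ene-1-carbaldehyde (racemate, relative configuration shown) | O=C[C@]1(C)CC=CC[C@H]1C
F10 | step 1 | rac-(1R*,6R*)-1,6-dimethylcyclohex-3-ene-1-carboxylic acid (racemate, relative configuration shown) | OC(=O)[C@]1(C)CC=CC[C@H]1C
F11 | step 1 | (1R,6R)-1,6-dimethylcyclohex-3-ene-1-carboxylic acid | OC(=O)[C@]1(C)CC=CC[C@H]1C
F12 | step 1 | [(1R,6R)-1,6-dimethylcyclohex-3-en-1-yl]methanol | OC[C@]1(C)CC=CC[C@H]1C
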